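Plan this run from its leaner neighbour, charged with 0.070 M of reagent, and decide before charging whether the recipe below needs a longer run, more initiator, or just the reagent it names.

substrate 0.40 M (fed, over 2.0 s); reagent 0.280 M; transfer agent 0.0200 M; initiator 10 mM; time 12 min; the fed solution adds 0.25 times the starting volume

1. conversion of substrate at 12 min
2. amount of target at 12 min, in percent of the substrate charged
3. amount of side product at 12 min, in percent of the substrate charged

- in percentages every species weighs as the substrate in it: one ended chains B counts as two
- where a step has two of a species, its rate is k times that concentration squared, and two are used at each turn
- charges are per starting volume, the dose included; the dosed solution carries all of it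
- run time (flask): 12 min

    initiator → 2 initiating radical (k1 = 0.013 s⁻¹)
    2 idle radical → ended radicals (k2 = 5.3 × 10⁶ M⁻¹ s⁻¹)
    transfer agent + first chain carrier → side product + idle radical (k3 = 1.3 × 10⁵ M⁻¹ s⁻¹)
    2 first chain carrier → ended chains B (k4 = 1.2 × 10⁹ M⁻¹ s⁻¹)
    substrate + second chain carrier → by-product + first chain carrier (k5 = 1.5 × 10⁵ M⁻¹ s⁻¹)
    substrate + initiating radical → capped initiator + first chain carrier (k6 = 9.1 × 10⁵ M⁻¹ s⁻¹)
    reagent + first chain carrier → target + second chain carrier (k7 = 5.9 × 10⁵ M⁻¹ s⁻¹)
    2 second chain carrier → ended chains A (k8 = 1 × 10⁸ M⁻¹ s⁻¹)

Write the substrate's ledger first. The initiator splits into two initiating radicals, and each takes one substrate to become a first chain carrier. That carrier takes one reagent, giving one target and a second chain carrier, which takes one substrate and returns the first chain carrier. So each target costs one reagent and one substrate, and each radical started costs one substrate more. Suppose the reagent is the limiting reagent and is used up, and the initiator with it. Target then stands at 70.0% of the substrate charged. Keep 75.0% as the substrate toll, the reagent charge plus twice the initiator charge, over the substrate charge.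

Now ask whether the chains last. Reckon as if each chain ends at the transfer agent, so that radicals made balance radicals captured. At the starting charges, the reagent's half-life then comes to 11.7 s. Because that is shorter than the initiator's half-life of 0.89 min by its own split, expect the reagent to go first. Commit, then: charge as written, and expect the toll as conversion.

The forecast says 74.8% conversion, 70% target and 4.1% side product, since “the reagent is essentially fully consumed”. The simulation gives 74.9%, 70.0% and 4.28%, so conversion lies 0.10 percentage points below the toll.

This flask has come to rest. Target already stands at 69.8% after 2.40 min, and over the second half of the run the shares moved by up to 0.049 points. At the end 0.015% of the reagent and 0.0086% of the initiator remain, beside 14% of the transfer agent. Ten times the time gives 74.9% conversion, 70.0% target and 4.28% side product, so leave the time as it is.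

Take the toll to the neighbour with 0.070 M of reagent: it gives 22.5% conversion, with target at 17.5%. Computed, that neighbour ends at 22.5% conversion and 17.5% target.

(The numbers were drawn at random within sensible limits.)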